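## Structural features

The target has three rings: ring A, an enolised 2-acylcyclohexane-1,3,5-trione (C1 to C6), is joined through the spiro carbon C5 to a cis-fused hydrindane made of the six-membered ring B (C5, C7, C8, C9, C10, C11) and the five-membered ring C (C8, C9, C12, C13, C14). Four contiguous stereocentres run C14–C8–C9–C10, two of them tertiary methyl carbinols; the spiro centre C5 touches this array only through the methylenes C7 and C11, and the quaternary C3 (methyl, prenyl) and the acyl α-carbon lie further away still. On ring B the groups C6, C12, C14 and O10 sit on one face and C4, H8, H9 and the C10 methyl on the other, and O14 points toward C7, so both hydroxyl groups are syn to the same ring A carbonyl, C6. Fragile elements are the two tertiary alcohols (ionisation, dehydration), the polycarbonyl system with non-enolisable C3 and C5 (retro-Claisen cleavage under base), the prenyl alkene next to enols (acid-induced cyclisation) and the epimerisable α-centre of the 2-methylbutanoyl group. The real difficulty is that C5 is flanked by two carbonyl carbons, C4 and C6, which differ only in what ring A carries three bonds away, and that C3 must be set far from every other stereocentre. The key step uses the fact that C5 carries C4 and C6 as two ketone carbons of one six-membered ring: this pattern results when the carbonyl carbon of a ring B ketone, flanked by the methylenes C7 and C11, is inserted between the two oxygenated carbons of a five-membered enediol, so ring A can be added as a locally symmetric block and C5 needs no control at that moment.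

## Logic of the disconnections

28 is cut at the bond from C3 to the prenyl CH2, giving 26 and 27. The enolised triketone is a soft carbon nucleophile and C3 is its only carbon whose alkylation gives a stable product. The gain is that the C3 stereocentre disappears and the prenyl alkene is never exposed to the acidic steps. The forward step must give C- not O-allylation, the linear prenyl isomer, and a facial choice imposed by a chiral catalyst, because C3 lies about 4 Å from the nearest stereogenic carbon.

26 is cut at the C1–acyl bond, giving 23 and 24. A cyclic 1,3-dione is C-acylated through its enol ester. The gain is removal of the side chain and its stereocentre. The forward step must acylate C1 and not C3, and must not racemise the α-carbon of 24.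

23 is traced back to 21 by two functional-group changes: the C2 carbonyl returns to its dithiane and the C6 carbonyl with both hydroxyls returns to a bridged ketal. This puts the protected form of every ring A oxygen except O4 into one intermediate. The forward step needs a thiophile that does not oxidise enols, and acid rather than base.

21 is cut at the C3–CH3 bond, giving 20. With C6 locked as a ketal, C4 is the only ketone and C3 its only enolisable neighbour, so this alkylation is what tells the two sides of ring A apart for the rest of the route. The forward step must stop at mono-methylation.

20 is cut at the two C6–O bonds (to O10 and to O14), giving 18 by way of 19. Both hydroxyls lie on the ring B face that carries only one of the two carbonyls, so intramolecular ketalisation names that carbonyl C6 and makes C5 stereogenic without any external control. The gain is a ring A with a local mirror plane. The forward step must remove silicon under acid (an alkoxide next to the non-enolisable 1,3-dione would cleave it) and must close both rings.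

18 is cut at C4–C5 and C5–C6, giving 12 and 16 (by way of 17). A quaternary carbon between two ring carbonyls is the retron of geminal acylation. The gain is the largest of the route: ring A is split off as a symmetric five-carbon unit from a hydrindanone that holds all four contiguous stereocentres. The forward step must add to the ketone faster than it eliminates the C10 silyloxy group, and must then complete the acyl shift.

16 is cut at the enediol C=C bond, giving 15, and 15 at its two C–S bonds, giving 13 and 14. The enediol is the product of an acyloin ring closure of a diester, and the thioketal masks the central ketone during it. The forward steps need the sulfur to survive dissolving sodium.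

12 is traced back to 11 (two Si–O bonds), to 10 (oxidation level of C5) and to 9 (cut of the C10–CH3 bond). Delivering the methyl group to a C10 ketone from the convex face puts O10 on the concave face, which an oxygen-delivering reaction could not do. The gain is that C10 is set by the ring fusion alone. The forward step needs a non-basic methyl donor so that the β-hydroxy ketone neither enolises nor undergoes retro-aldol cleavage.

9 is cut at C5–C11 (aldol), giving 8. Of the possible enol/carbonyl pairings only the methyl group C11 attacking C5 closes a six-membered ring. The gain is that ring B opens to a cyclopentane with an acetyl group and a masked aldehyde. The forward step must avoid dehydration and C9 epimerisation.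

8 is traced back to 7 (C10 carbonyl from an isopropenyl group) and 7 to 6 (lactol from lactone). The isopropenyl group and the lactone are exactly what an ene reaction delivers. The forward steps need the lactone reduced before the ketone exists.

6 is cut at C8–C9 with return of one hydrogen from C7 to a methyl group on C10, giving 5. Because the enophile is inside the lactone ring, ring C can only form cis-fused to it and the hydrogen transfer forces C10 onto the same face. Two stereocentres are thus removed and both derive from C14. The forward step must be concerted (thermal).

5 is traced back to 3 (C7=C8 unsaturation), 3 to 2 (oxidation level of C5) and 2 to 1 (cut of C5–C7). 1 already holds C14 in the correct configuration and every ring B and ring C carbon except C5, which is added as a one-carbon carbonyl unit at the terminal vinyl carbon. The forward steps need regioselective formylation and must leave the trisubstituted alkene alone.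

## Other disconnections considered

Alternative 1: the cut is C7–C8 in ring B. Forward, the N-acyloxyphthalimide A1 would be reduced at a cathode. In A1, C5 is a malonate carbon carrying the activated acetic acid arm (C7) and a keto arm (C11–C10) that ends in the cyclopentenyl ketone. Decarboxylation leaves a primary C7 radical, which adds 6-endo to the enone β-carbon C8; protonation of the enolate at C9 gives the cis-hydrindanone malonate A2.
- In favour: ring B and the ring fusion arise in one tin-free step from a substrate whose only stereocentre is the C14 carbinol. The nucleophilic radical and the enone are polarity-matched. The C10 ketone of A2 would later take its methyl group from the convex face, the same argument used here in step 8. C5 already carries C4 and C6 as esters.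
- Against it here: the face of C8 that is attacked is decided only by the neighbouring C14 centre (methyl against hydroxyl). The C9 protonation must give the cis fusion kinetically next to an epimerisable ketone. Ring A must then be built from two diastereotopic esters by double acylation of a three-carbon unit, a harder closure than a ring expansion.
- Comparison: on structure both plans leave ring A locally symmetric at C5 and both need the hydroxyl groups to tell C4 from C6. Here the malonate is the equal or the better, since one ester could lactonise onto a syn hydroxyl at once. On mechanism the radical closure is milder toward the oxygen functions than BF3, a point for the alternative; the chosen plan has C8 and C9 fixed before its key step and creates no stereocentre in it. On step economy the alternative should be similar up to A2 and longer after it.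

Alternative 2: the cut is C8–C14 in ring C. Forward, the cyclohexenyl aldehyde A3 would undergo intramolecular hydroacylation under a cationic rhodium bisphosphine catalyst. A3 is ring B with a C7=C8 double bond, C9 carrying the chain that ends in the C14 aldehyde, C10 as a silylated carbinol and C5 as a malonate. Oxidative addition of the aldehyde C–H bond, insertion of C7=C8 and reductive elimination would close ring C as the cyclopentanone A4.
- In favour: the step is catalytic, redox-neutral and atom-economic. The 4-pentenal geometry allows only the five-membered ketone and the short tether forces cis fusion. The C14 ketone would then take methyl from the convex face, giving O14 syn to C7 as required.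
- Against it here: the alkene is 1,2-disubstituted and part of a ring, a class in which decarbonylation of the acyl rhodium hydride competes with insertion. A quaternary silyloxy carbon sits next to the reacting chain. The stereochemical burden moves to the substrate: A3 needs C9 and C10 set on an otherwise unbiased cyclohexene, whereas the chosen plan draws C8, C9 and C10 from the C14 centre of 1.
- Comparison: on structure A4 is a close relative of 12 with the roles of C10 and C14 exchanged. On mechanism the alternative's ring closure is the better: one catalytic step with no oxidation-level adjustments, against steps 5 to 9 here. On step economy that advantage is expected to be lost again in the enantioselective synthesis of A3 and in the malonate-to-ring A sequence, so the totals should be comparable.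

Alternative 3: the cut is C5–C11, with ring A coming from an aromatic acylphloroglucinol. Forward, the eight-membered aryl allyl ether A5 would be heated. In A5 the C4 oxygen is linked through a methylene to C10, which carries the exocyclic C11 methylene, and C7 is attached to the aromatic C5. The [3,3] shift forms C5–C11, turns the C4 ether oxygen into the C4 carbonyl, leaves a new exocyclic methylene on C10 and contracts the large ring to ring B, giving the spiro dienone A6.
- In favour: this is the most convergent plan. The acyl group and the C3 methyl are already on the arene, so no dithiane, no geminal acylation and no late acylation are needed. Because the tether oxygen is O4, the distinction between C4 and C6 and the configuration of C5 follow from the ring without a marking step; on this point the alternative is better than the chosen plan.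
- Against it here: the shift ends on an already substituted ortho carbon, so the product is a dearomatised dienone that can revert or rearrange further and must be more stable than A5 for the reaction to proceed. The medium ring must be made first and must reach a chair-like transition state. The C10 carbinol would then have to come from hydration of the exocyclic alkene, which delivers oxygen to the convex face, the opposite of what the target needs; the chosen plan delivers carbon to that face in step 8.
- Comparison: on structure the alternative solves C5 and leaves C10 open, the chosen plan the reverse. On mechanism a reagent-free pericyclic step is at least the equal of a Lewis-acid cascade in functional-group tolerance. On step economy the alternative would be shorter after its key step but pays for it in the synthesis of A5.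

Key step: step 13

Remark on the chemistry: target atom numbers (C1 to C14) are used for all intermediates; ring A compounds 22, 23, 25 and 26 are drawn as single tautomers although they should exist as enol mixtures; the configuration of C8, C9, C10 and C14 in 12, 17 and 18 was checked against the target and agrees, and the one amendment made to the usual reading is that O14 as well as O10 is syn to the carbonyl that becomes C6, which step 14 exploits.

## Steps

Step 1
Reactants: 1 (R)-linalool
Product: 2 (5R)-5-methyl-5-(4-methylpent-3-en-1-yl)oxolan-2-ol (lactol; both C2 epimers)
Conditions: Rh(acac)(CO)2 (0.5 mol%), PPh3, CO/H2 (1:1, 20 bar), toluene, 70 °C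
Reagents that add atoms: carbon monoxide, [C-]#[O+]
Why: Rhodium-catalysed hydroformylation places the formyl carbon (C5) on the terminal vinyl carbon C7 because the internal carbon is neopentylic, and the tertiary hydroxyl closes on the aldehyde to give the lactol. The trisubstituted alkene does not react and C14 keeps the configuration of 1.

Step 2
Reactants: 2 lactol
Product: 3 (5R)-5-methyl-5-(4-methylpent-3-en-1-yl)oxolan-2-one
Conditions: PhI(OAc)2, 2,2,6,6-tetramethylpiperidin-1-oxyl (10 mol%), CH2Cl2, rt
Reagents that add atoms: none
Why: Oxoammonium-mediated oxidation of a lactol to the lactone; the electron-rich alkene is inert to this oxidant.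

Step 3
Reactants: 3 lactone
Product: 5 (5R)-5-methyl-5-(4-methylpent-3-en-1-yl)furan-2(5H)-one, via α-phenylselanyl lactone 4 (not isolated)
Conditions: LiN(iPr)2, THF, −78 °C; PhSeCl; then 30% H2O2, pyridine, CH2Cl2, 0 °C to rt
Reagents that add atoms: none
Why: α-Selenenylation of the lactone enolate at C7 followed by selenoxide syn-elimination toward C8, the only carbon with β-hydrogens, gives the butenolide. Cold H2O2 oxidises selenium much faster than the trisubstituted alkene.

Step 4
Reactants: 5 butenolide
Product: 6 (3aS,4S,6aR)-6a-methyl-4-(prop-1-en-2-yl)hexahydro-2H-cyclopenta[b]furan-2-one
Conditions: 1,2-dichlorobenzene (0.02 M), 2,6-di-tert-butyl-4-methylphenol (cat.), sealed tube, 200–220 °C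
Reagents that add atoms: none
Why: Intramolecular Alder-ene reaction of a 1,6-diene with an enoate enophile: C9 of the trisubstituted alkene bonds to the butenolide β-carbon C8 while an allylic methyl hydrogen passes to C7. Because the enophile is part of the lactone, ring C can only form cis-fused to it (C7 and O14 on one face), and the hydrogen can reach C7 only when C10 lies over the lactone, which places the isopropenyl group cis to C7; C8 and C9 are thus both set from C14.

Step 5
Reactants: 6 bicyclic lactone
Product: 7 (3aS,4S,6aR)-6a-methyl-4-(prop-1-en-2-yl)hexahydro-2H-cyclopenta[b]furan-2-ol (both C2 epimers)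
Conditions: iBu2AlH (1.1 equiv), CH2Cl2, −78 °C; aq. potassium sodium tartrate
Reagents that add atoms: none
Why: Partial reduction of a γ-lactone stops at the aluminium hemiacetal at −78 °C. It is done before the ozonolysis because the hydride would also reduce the ketone formed in step 6.

Step 6
Reactants: 7 lactol
Product: 8 1-[(3aS,4S,6aR)-2-hydroxy-6a-methylhexahydro-2H-cyclopenta[b]furan-4-yl]ethan-1-one
Conditions: O3, CH2Cl2/MeOH, −78 °C; then Me2S, −78 °C to rt
Reagents that add atoms: ozone, [O-][O+]=O
Why: Ozonolysis of the 1,1-disubstituted alkene with reductive work-up turns isopropenyl into acetyl, i.e. the C10 carbonyl with the methyl group that becomes C11. The conditions are neutral, so C9 next to the new ketone is not epimerised.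

Step 7
Reactants: 8 keto lactol
Product: 9 (1R,3aS,7aS)-1,6-dihydroxy-1-methyloctahydro-4H-inden-4-one (both C6 epimers)
Conditions: L-proline (30 mol%), DMSO, rt
Reagents that add atoms: none
Why: Amine-catalysed intramolecular aldol addition (6-enolexo) of the methyl ketone, through its less substituted enamine, to the aldehyde in equilibrium with the lactol; it forms C5–C11 and ring B. Only this pairing closes a six-membered ring (attack from C9 or from C7 would give four-membered rings), and the new C5 carbinol centre is irrelevant because step 9 oxidises it.

Step 8
Reactants: 9 ketol
Product: 10 (3R,3aS,7R,7aS)-3,7-dimethyloctahydro-1H-indene-3,5,7-triol (both C5 epimers)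
Conditions: MeLi/CeCl3 (6 equiv each, premixed at −78 °C), THF, −78 °C; aq. NH4Cl
Reagents that add atoms: methyllithium, [Li]C (transferred as MeCeCl2)
Why: Organocerium 1,2-addition to the C10 ketone; the reagent is nucleophilic but barely basic, so the β-hydroxy ketone neither enolises nor undergoes retro-aldol cleavage. The methyl group enters from the convex face, anti to ring C (the C12 bond on C9 blocks the concave side), which puts CH3 on the H9 face and O10 cis to C12 as in the target.

Step 9
Reactants: 10 triol
Product: 11 (3R,3aS,7R,7aS)-3,7-dihydroxy-3,7-dimethyloctahydro-5H-inden-5-one
Conditions: Dess–Martin periodinane (1.2 equiv), pyridine, CH2Cl2, 0 °C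
Reagents that add atoms: none
Why: Only the C5 carbinol is secondary, so a mild periodinane oxidation gives the β-hydroxy ketone chemoselectively; pyridine buffering avoids dehydration of the C10 carbinol.

Step 10
Reactants: 11 dihydroxy ketone
Product: 12 (3R,3aS,7R,7aS)-3,7-bis[(tert-butyldimethylsilyl)oxy]-3,7-dimethyloctahydro-5H-inden-5-one
Conditions: TBSOTf (3 equiv), 2,6-lutidine, CH2Cl2, −78 to 0 °C
Reagents that add atoms: tert-butyldimethylsilyl trifluoromethanesulfonate, CC(C)(C)[Si](C)(C)OS(=O)(=O)C(F)(F)F
Why: A silyl triflate with a hindered pyridine base silylates both tertiary carbinols; any silyl enol ether of the ketone is cleaved again on mild aqueous work-up. One group type is used on both oxygens so that a single acid treatment frees both together in step 14.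

Step 11
Reactants: 13 dimethyl 3-oxopentanedioate; 14 propane-1,3-dithiol
Product: 15 dimethyl 2,2'-(1,3-dithiane-2,2-diyl)diacetate
Conditions: BF3·OEt2 (0.3 equiv), CH2Cl2, 0 °C to rt
Reagents that add atoms: none
Why: Lewis-acid dithioketalisation of the ketone; the thioketal removes the acidic 1,3-dicarbonyl character that would interfere with the acyloin step and later serves as the masked C2 carbonyl.

Step 12
Reactants: 15 dithiane diester
Product: 16 2,3-bis(trimethylsilyloxy)-6,10-dithiaspiro[4.5]dec-2-ene
Conditions: Na (4.4 equiv), Me3SiCl (5 equiv), toluene, reflux
Reagents that add atoms: chlorotrimethylsilane, C[Si](C)(C)Cl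
Why: Acyloin condensation with in situ silylation (Rühlmann variant) closes the five-membered ring and traps the enediolate as the bis(silyl enol ether). The thioketal carbon is not adjacent to either ester carbonyl, so no β-elimination of sulfur is available to the intermediates.

Step 13
Reactants: 12 bis-TBS hydrindan-5-one; 16 bis(silyloxy)cyclopentene
Product: 18 bis-TBS spiro dione (ring A = cyclohexane-1,3-dione with C4 and C6 carbonyls and C2 as 1,3-dithiane; spiro at C5 to the hydrindane of 12), via silyloxy ketol adduct 17 (not isolated)
Conditions: 16 (3 equiv), BF3·OEt2 (1.5 equiv), CH2Cl2, −78 °C; then CF3CO2H, −78 °C to rt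
Reagents that add atoms: none
Why: BF3 coordinates the C5 ketone and one enol carbon of 16 adds to it (Mukaiyama aldol addition), giving the 2-silyloxy-2-(1-hydroxyalkyl)cyclopentanone 17 and the first C5–C(O) bond. Acid then ionises the tertiary C5–O bond and the neighbouring acyl carbon migrates from the ring carbon to C5 (pinacol-type 1,2-acyl shift), which forms the second bond and widens the five-membered ring to the six-membered 1,3-dione. The closest known reaction type is the geminal acylation of ketones and ketals with 1,2-bis(trimethylsilyloxy)cycloalkenes. Ring A is therefore closed by ring expansion and not by cyclisation, so no ring-closure mode has to be satisfied, and the two new bonds (C4–C5 and C5–C6) both end on C5. No stereocentre is created: 16 is symmetric, ring A in 18 has a local mirror plane and C5 carries two constitutionally identical arms. The selectivity needed is chemoselectivity: addition must beat Lewis-acid enolisation toward C11, which would expel the C10 silyloxy group; low temperature, an excess of 16 and the unhindered position of the carbonyl between two methylenes favour addition, and once C5 is quaternary the elimination path no longer exists. Thioketal sulfur should not bind BF3 strongly enough to stop the reaction and tertiary TBS ethers should tolerate the short acid treatment; partial loss of silyl groups would be harmless because step 14 removes both.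

Step 14
Reactants: 18 bis-TBS spiro dione
Product: 20 bridged ketal (C6 bonded to both O10 and O14; C4 ketone; C2 dithiane; C5 configured as in the target), via diol dione 19 (not isolated)
Conditions: 48% aq. HF, MeCN, 0 °C to rt; concentrate; then camphor-10-sulfonic acid (10 mol%), 4 Å molecular sieves, CH2Cl2, rt
Reagents that add atoms: none
Why: Desilylation is run under acid because a free alkoxide beside the non-enolisable 1,3-dione would start a retro-Claisen cleavage. Both hydroxyls lie on the ring B face that carries only one of the two carbonyls, so acid-catalysed intramolecular ketalisation can engage that carbonyl alone; it becomes C6, and C5 and C6 are thereby fixed by the configuration of C10 and C14, with C4 on the face of the C10 methyl as in the target.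

Step 15
Reactants: 20 bridged ketal
Product: 21 C3-methyl bridged ketal (C3 epimers)
Conditions: LiN(SiMe3)2 (1.1 equiv), THF, −78 °C; MeI, −78 to −20 °C
Reagents that add atoms: iodomethane, CI
Why: With C6 locked as a ketal, C4 is the only ketone and C3 its only enolisable position (C5 is quaternary), so the lithium enolate forms and is C-methylated regiospecifically. The configuration at C3 does not matter because this centre is enolised after step 16.

Step 16
Reactants: 21 C3-methyl bridged ketal
Product: 23 C3-methyl trione diol (C2, C4 and C6 carbonyls; free C10 and C14 carbinols), via ketal dione 22 (not isolated)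
Conditions: Hg(ClO4)2 (2.2 equiv), THF/H2O (5:1), 0 °C; then 1 M aq. HCl, rt
Reagents that add atoms: water, O
Why: Divalent mercury is a non-oxidising thiophile that removes the dithiane without attacking the enol that appears (Corey–Seebach-type unmasking), and the liberated perchloric acid, reinforced by HCl, hydrolyses the bridged ketal; the fully enolised triketone is the thermodynamic sink. Acid is kept throughout so that no retro-Claisen cleavage at C5 can start.

Step 17
Reactants: 23 C3-methyl trione diol; 24 (S)-2-methylbutanoic acid
Product: 26 C1-acyl C3-methyl trione (the target without its prenyl group), via enol ester 25 (not isolated)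
Conditions: N,N'-dicyclohexylcarbodiimide (1.2 equiv), 4-(dimethylamino)pyridine (1.2 equiv), CH2Cl2, 0 °C to rt
Reagents that add atoms: none
Why: Carbodiimide coupling gives the enol ester 25 and the aminopyridine transfers the acyl group from oxygen to carbon (Steglich-type O-to-C acyl shift of a cyclic 1,3-dione). C1 is the only ring carbon where C-acylation gives an enolisable, hydrogen-bonded triketone, since C3 already carries the methyl group; the tertiary alcohols are too hindered to be esterified and no ketene is formed, which protects the α-centre of 24.

Step 18
Reactants: 26 C1-acyl C3-methyl trione; 27 prenyl acetate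
Product: 28 target
Conditions: Pd2(dba)3·CHCl3 (2.5 mol%), (S,S)-N,N'-(cyclohexane-1,2-diyl)bis[2-(diphenylphosphanyl)benzamide] (7.5 mol%), Et3N (1.2 equiv), CH2Cl2, rt
Reagents that add atoms: none
Why: Tsuji–Trost allylic alkylation: zerovalent palladium ionises 27 to a 1,1-dimethylallyl complex, which the soft triketone enolate attacks at the unsubstituted terminus (linear prenyl) through C3; O-allylation is reversible under the catalyst and C1 cannot give a stable product. The new C3 centre (prenyl on the C11 face of ring A) is to be set by the chiral ligand pocket, which is reasonable because the substrate's own facial bias at this remote carbon should be small.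

## Compound list

1 | (R)-linalool, (3R)-3,7-dimethylocta-1,6-dien-3-ol | C=C[C@](C)(O)CCC=C(C)C | starting material
2 | (5R)-5-methyl-5-(4-methylpent-3-en-1-yl)oxolan-2-ol, both C2 epimers | CC(C)=CCC[C@]1(C)CCC(O)O1 | intermediate
3 | (5R)-5-methyl-5-(4-methylpent-3-en-1-yl)oxolan-2-one | CC(C)=CCC[C@]1(C)CCC(=O)O1 | intermediate
4 | (5R)-5-methyl-5-(4-methylpent-3-en-1-yl)-3-(phenylselanyl)oxolan-2-one, C3 epimers, not isolated | CC(C)=CCC[C@]1(C)CC([Se]c2ccccc2)C(=O)O1 | intermediate
5 | (5R)-5-methyl-5-(4-methylpent-3-en-1-yl)furan-2(5H)-one | CC(C)=CCC[C@]1(C)C=CC(=O)O1 | intermediate
6 | (3aS,4S,6aR)-6a-methyl-4-(prop-1-en-2-yl)hexahydro-2H-cyclopenta[b]furan-2-one | O=C1C[C@H]2[C@H](CC[C@@]2(C)O1)C(C)=C | intermediate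
7 | (3aS,4S,6aR)-6a-methyl-4-(prop-1-en-2-yl)hexahydro-2H-cyclopenta[b]furan-2-ol, both C2 epimers | OC1C[C@H]2[C@H](CC[C@@]2(C)O1)C(C)=C | intermediate
8 | 1-[(3aS,4S,6aR)-2-hydroxy-6a-methylhexahydro-2H-cyclopenta[b]furan-4-yl]ethan-1-one | OC1C[C@H]2[C@H](CC[C@@]2(C)O1)C(C)=O | intermediate
9 | (1R,3aS,7aS)-1,6-dihydroxy-1-methyloctahydro-4H-inden-4-one, both C6 epimers (C10 ketone, C5 carbinol, C14 carbinol) | OC1C[C@H]2[C@H](CC[C@@]2(C)O)C(=O)C1 | intermediate
10 | (3R,3aS,7R,7aS)-3,7-dimethyloctahydro-1H-indene-3,5,7-triol, both C5 epimers | OC1C[C@H]2[C@H](CC[C@@]2(C)O)[C@](C)(O)C1 | intermediate
11 | (3R,3aS,7R,7aS)-3,7-dihydroxy-3,7-dimethyloctahydro-5H-inden-5-one | O=C1C[C@H]2[C@H](CC[C@@]2(C)O)[C@](C)(O)C1 | intermediate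
12 | (3R,3aS,7R,7aS)-3,7-bis[(tert-butyldimethylsilyl)oxy]-3,7-dimethyloctahydro-5H-inden-5-one (key-step precursor) | O=C1C[C@H]2[C@H](CC[C@@]2(C)O[Si](C)(C)C(C)(C)C)[C@](C)(O[Si](C)(C)C(C)(C)C)C1 | intermediate
13 | dimethyl 3-oxopentanedioate | COC(=O)CC(=O)CC(=O)OC | starting material
14 | propane-1,3-dithiol | SCCCS | starting material
15 | dimethyl 2,2'-(1,3-dithiane-2,2-diyl)diacetate | COC(=O)CC1(CC(=O)OC)SCCCS1 | intermediate
16 | 2,3-bis(trimethylsilyloxy)-6,10-dithiaspiro[4.5]dec-2-ene | C[Si](C)(C)OC1=C(O[Si](C)(C)C)CC2(C1)SCCCS2 | intermediate
17 | aldol adduct: 3-(trimethylsilyloxy)-6,10-dithiaspiro[4.5]decan-2-one carrying at C3 the 5-hydroxy-hydrindan-5-yl group of 12 (bis-TBS), mixture at the two new centres, not isolated | C[Si](C)(C)OC1(C(=O)CC2(C1)SCCCS2)C3(O)C[C@H]4[C@H](CC[C@@]4(C)O[Si](C)(C)C(C)(C)C)[C@](C)(O[Si](C)(C)C(C)(C)C)C3 | intermediate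
18 | spiro dione: ring A cyclohexane-1,3-dione (C4, C6) with C2 as 1,3-dithiane, spiro at C5 to the cis-hydrindane with C10 and C14 as TBS ethers (key-step product) | O=C1CC2(SCCCS2)CC(=O)C13C[C@H]4[C@H](CC[C@@]4(C)O[Si](C)(C)C(C)(C)C)[C@](C)(O[Si](C)(C)C(C)(C)C)C3 | intermediate
19 | diol dione: 18 with both silyl groups removed, not isolated | O=C1CC2(SCCCS2)CC(=O)C13C[C@H]4[C@H](CC[C@@]4(C)O)[C@](C)(O)C3 | intermediate
20 | bridged ketal: C6 bonded to O10 and O14, C4 ketone, C2 dithiane, C5 as in the target | O=C1[C@]2(C[C@H]3[C@H](CC[C@@]3(C)O4)[C@](C)(O5)C2)[C@@]45CC6(SCCCS6)C1 | intermediate
21 | C3-methyl derivative of 20, C3 epimers | O=C1[C@]2(C[C@H]3[C@H](CC[C@@]3(C)O4)[C@](C)(O5)C2)[C@@]45CC6(SCCCS6)C1C | intermediate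
22 | ketal dione: 21 with the dithiane replaced by the C2 ketone, not isolated | O=C1[C@]2(C[C@H]3[C@H](CC[C@@]3(C)O4)[C@](C)(O5)C2)[C@@]45CC(=O)C1C | intermediate
23 | C3-methyl trione diol: ring A with C2, C4, C6 carbonyls (enol tautomers), C3 methyl, free C10 and C14 carbinols | CC1C(=O)[C@]2(C[C@H]3[C@H](CC[C@@]3(C)O)[C@](C)(O)C2)C(=O)CC1=O | intermediate
24 | (S)-2-methylbutanoic acid | CC[C@H](C)C(=O)O | starting material
25 | enol (S)-2-methylbutanoate of 23 (drawn at O2), not isolated | CC[C@H](C)C(=O)OC1=CC(=O)[C@@]2(C[C@H]3[C@H](CC[C@@]3(C)O)[C@](C)(O)C2)C(=O)C1C | intermediate
26 | C1-[(S)-2-methylbutanoyl] C3-methyl trione diol (target without prenyl), dienol tautomer | CC[C@H](C)C(=O)C1=C(O)C(C)=C(O)[C@]2(C[C@H]3[C@H](CC[C@@]3(C)O)[C@](C)(O)C2)C1=O | intermediate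
27 | prenyl acetate, 3-methylbut-2-en-1-yl acetate | CC(=O)OCC=C(C)C | starting material
28 | target | CC[C@H](C)C(=O)C1=C(O)[C@@](C)(CC=C(C)C)C(=O)[C@]2(C[C@H]3[C@H](CC[C@@]3(C)O)[C@](C)(O)C2)C1=O | target

## Step count and least certain steps

Total step count: 18. Longest linear sequence: 16 steps (steps 1 to 10 and 13 to 18); steps 11 and 12 form the two-step branch to 16.

Step 13 (key step). What may go wrong: Lewis-acid enolisation of the ketone toward C11 with loss of the C10 silyloxy group can compete with the aldol addition. The acyl shift of the five-membered ketol is also slower than in the cyclobutene series, so silyl ether cleavage during a prolonged acid treatment may overtake it. Fallback: it sets out from 12, which would be converted with HC(OMe)3 and a pyridinium sulfonate in MeOH into the dimethyl ketal F1. F1 would react with 16 and BF3·OEt2 through an oxocarbenium ion (the acetal form of the Mukaiyama addition), which cannot enolise. The methoxy ketol so formed would rearrange on addition of CF3CO2H, and the route is rejoined at 18.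

Step 4. What may go wrong: at the temperature the ene reaction needs, the other ene mode (bond to C10 with hydrogen taken from C12, giving a six-membered ring) or oligomerisation of the butenolide may compete. A Lewis acid would lower the temperature but opens a stepwise cationic path that no longer guarantees the cis relation. Fallback: a radical route from 1 to 6 that avoids 5. Atom-transfer (Kharasch) addition of BrCCl3 to the vinyl group of 1, followed by 5-exo cyclisation onto the trisubstituted alkene, would give the tertiary bromide F2. KOtBu would eliminate to the isopropenyl trichloride F3. AgNO3 in aqueous acetone would hydrolyse the trichloromethyl group with participation of the C14 hydroxyl, and only the isomer with C7 cis to O14 can lactonise, so the route is rejoined at 6.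

Step 7. What may go wrong: dehydration of the ketol to the enone, which removes the C5 oxygen needed in step 9, and epimerisation at C9 through the more substituted enamine or enol of the methyl ketone. Fallback: a Reformatsky-type closure that makes the C10 carbinol directly, setting out from 6. ClCH2Li (from ICH2Cl and MeLi, −78 °C) would add once to the lactone to give the chloromethyl ketone, held as its lactol F4. Ozonolysis would give the keto chloromethyl lactol F5. SmI2 (divalent samarium) would then reduce the C–Cl bond, and the samarium enolate would add through C11 to the C10 ketone. This bypasses steps 7 to 9 and rejoins the route at 11; the C10 configuration would then rest on a samarium chelate that includes O14 and would need to be confirmed.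

Step 14. What may go wrong: closure of only one of the two C6–O bonds (the five-membered ring from O10 is the more strained), leaving hemiketal and enol ether mixtures. Fallback: setting out from 19, azeotropic dehydration with camphor-10-sulfonic acid in benzene would be pushed to the single six-membered cyclic enol ether F6 (O14–C6=C1, O10–H free), in which C4 is again the only ketone. LiN(SiMe3)2 (2 equiv) and MeI would give its C3-methyl derivative F7, and Hg(ClO4)2 followed by aqueous acid would hydrolyse thioketal and enol ether together, rejoining the route at 23.

Step 18. What may go wrong: poor facial selectivity if an unforeseen substrate bias opposes the ligand, or attack at the substituted allyl terminus (reverse prenyl). Fallback: the order in which the two C3 substituents arrive is reversed so that the small electrophile comes last and any intrinsic facial preference works in the opposite sense. Setting out from 20, LiN(SiMe3)2 and prenyl bromide would give the C3-prenyl bridged ketal F8; Hg(ClO4)2 then aqueous acid the C3-prenyl trione diol F9; acylation with 24 as in step 17 the C1-acyl C3-prenyl trione F10; and C-methylation with MeI and NaOMe in MeOH would rejoin the route at 28. The price is exposure of the prenyl group to the acidic unmasking.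

## Further compounds

F1 | step 13 | dimethyl ketal of 12 (5,5-dimethoxy hydrindane, C10 and C14 as TBS ethers) | COC1(OC)C[C@H]2[C@H](CC[C@@]2(C)O[Si](C)(C)C(C)(C)C)[C@](C)(O[Si](C)(C)C(C)(C)C)C1
F2 | step 4 | 3-(2-bromopropan-2-yl)-1-methyl-2-(2,2,2-trichloroethyl)cyclopentan-1-ol, all-cis as in 6 | ClC(Cl)(Cl)C[C@H]1[C@H](CC[C@@]1(C)O)C(C)(C)Br
F3 | step 4 | 1-methyl-3-(prop-1-en-2-yl)-2-(2,2,2-trichloroethyl)cyclopentan-1-ol, all-cis as in 6 | ClC(Cl)(Cl)C[C@H]1[C@H](CC[C@@]1(C)O)C(C)=C
F4 | step 7 | 2-(chloromethyl) lactol of 6 (2-(chloromethyl)-6a-methyl-4-(prop-1-en-2-yl)hexahydro-2H-cyclopenta[b]furan-2-ol) | OC1(CCl)C[C@H]2[C@H](CC[C@@]2(C)O1)C(C)=C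
F5 | step 7 | 1-[2-(chloromethyl)-2-hydroxy-6a-methylhexahydro-2H-cyclopenta[b]furan-4-yl]ethan-1-one | OC1(CCl)C[C@H]2[C@H](CC[C@@]2(C)O1)C(C)=O
F6 | step 14 | six-membered cyclic enol ether (O14–C6=C1), C4 ketone, C2 dithiane, O10–H free | O=C1[C@]2(C[C@H]3[C@H](CC[C@@]3(C)O4)[C@](C)(O)C2)C4=CC5(SCCCS5)C1
F7 | step 14 | C3-methyl derivative of F6 | O=C1[C@]2(C[C@H]3[C@H](CC[C@@]3(C)O4)[C@](C)(O)C2)C4=CC5(SCCCS5)C1C
F8 | step 18 | C3-prenyl derivative of 20 | O=C1[C@]2(C[C@H]3[C@H](CC[C@@]3(C)O4)[C@](C)(O5)C2)[C@@]45CC6(SCCCS6)C1CC=C(C)C
F9 | step 18 | C3-prenyl trione diol | CC(C)=CCC1C(=O)[C@]2(C[C@H]3[C@H](CC[C@@]3(C)O)[C@](C)(O)C2)C(=O)CC1=O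
F10 | step 18 | C1-[(S)-2-methylbutanoyl] C3-prenyl trione diol | CC[C@H](C)C(=O)C1=C(O)C(CC=C(C)C)=C(O)[C@]2(C[C@H]3[C@H](CC[C@@]3(C)O)[C@](C)(O)C2)C1=O
A1 | alternative 1 | N-acyloxyphthalimide malonate with cyclopentenyl ketone arm | COC(=O)C(CC(=O)ON1C(=O)c2ccccc2C1=O)(CC(=O)C3=C[C@](C)(O)CC3)C(=O)OC
A2 | alternative 1 | cis-hydrindane C10 ketone malonate with C14 carbinol | COC(=O)C1(C(=O)OC)C[C@H]2[C@H](CC[C@@]2(C)O)C(=O)C1
A3 | alternative 2 | cyclohexenyl aldehyde malonate with C10 triethylsilyl ether | COC(=O)C1(C(=O)OC)C=C[C@H](CCC=O)[C@](C)(O[Si](CC)(CC)CC)C1
A4 | alternative 2 | cis-hydrindan-1-one malonate | COC(=O)C1(C(=O)OC)C[C@H]2[C@H](CCC2=O)[C@](C)(O[Si](CC)(CC)CC)C1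
A5 | alternative 3 | eight-membered aryl allyl ether of the acylphloroglucinol | CC[C@H](C)C(=O)c1c(O)c(C)c2OCC(=C)[C@H]3CC[C@@](C)(O)[C@H]3Cc2c1O
A6 | alternative 3 | spiro dienone with C10 exocyclic methylene | CC[C@H](C)C(=O)C1=C(O)C(C)=C(O)[C@]2(C[C@H]3[C@H](CC[C@@]3(C)O)C(=C)C2)C1=O
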